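**Fixed sum.** Passing between the phases or into the dormant form leaves the total of reagent unchanged, so your quick number can start from that sum. You suspected that faster transfer pays best. Here is the flask.

substrate 1.0 mM; reagent in the second phase 1.30 mM; protic impurity 0.100 mM; time 1.2 s; volume of the second phase over the first 2.0

* how much target and product in the second phase together there is at 1.2 s, in percent of the substrate charged
* the change that raises the amount of target and product in the second phase together at 1.2 s, in percent of the substrate charged most ("none" if none brings more than 2 percentage points) (oak / elm / ash / none)
* amount of target and product in the second phase together at 1.2 s, in percent of the substrate charged, after elm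

- oak: doubling the transfer coefficient of step 1, all else as stated
- elm: doubling the transfer coefficient of step 3, all else as stated
- ash: doubling the amount of reagent in the second phase, all else as stated

- what is said of target includes product in the second phase
- in the second phase: reagent in the second phase, product in the second phase; everything else is in the first
- charges count per volume of the first phase; a concentration in a rate is the amount of a species over the volume of its own phase; every rate counts per litre of the first phase
- run time (flask): 1.2 s

    reagent in the reaction phase ⇌ reagent in the second phase, rate k1*([reagent in the reaction phase] - [reagent in the second phase]/K1) per volume of the first phase (K1 = 1.2, k1 = 3.0 s⁻¹)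
    substrate + reagent in the reaction phase → target (k2 = 1400 M⁻¹ s⁻¹)
    target ⇌ product in the second phase, rate k3*([target] - [product in the second phase]/K3) per volume of the first phase (K3 = 0.32, k3 = 0.40 s⁻¹)
    target → decomposed product (k4 = 0.32 s⁻¹)
    reagent in the reaction phase → decomposition product (k5 = 1.5 × 10⁻⁴ s⁻¹)
    reagent in the reaction phase ⇌ dormant form (K6 = 0.72, k6 = 7.2 s⁻¹)
    reagent in the reaction phase + protic impurity → quenched reagent (k7 = 9600 M⁻¹ s⁻¹)

**Even spread.** For the zero of the scale, I take the reagent spread as its equilibria place it, with no reaction. For each unit of reagent in the reaction phase, the dormant form holds 0.72 and the second phase 2.40. So the free share, the part of the reagent standing free in the reaction phase, is 0.243. I take the protic impurity off the charge, one for one, which gives a free level of 0.291 mM.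

**My number.** The reaction phase starts empty and fills towards that level at 2.99 s⁻¹, so I subtract the lag from the run time. Treating the substrate as pseudo-first-order at the free level gives an exposure of 0.353. A target made midway through the run keeps 0.825 of itself. My figure is 24.6%, and elm appears in neither the share nor the exposure, so I hold 24.6% for it. Against your hunch, oak lifts the exposure to 0.421 and ash to 0.736, so my choice is ash.

**The forecast.** The forecast gave 23%, within 20% to 26%; 24% after elm, within 21% to 27%; and ash as the best change. Its ground: “Doubling the reagent charge raises the active reagent most”. My figure stands above its 23%.

**The result.** The flask gives 21.3%, and 21.6% after elm. The best change is ash, worth 17 percentage points, against 3.7 points for oak. At 1.20 s the flask holds 0.966 mM of reagent across the three forms; the free share, reckoned for the equilibrium spread, gives 0.234 mM on that sum, while [reagent in the reaction phase] reads 0.195 mM.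

**Second flask.** With 0.40 mM of protic impurity and the rest unchanged, the free share gives a level of 0.218 mM and a figure of 19.2%. That flask computes to 16.8%, with [reagent in the reaction phase] at 0.142 mM.

(The numbers of this flask were drawn at random within sensible limits; the result is computed.)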